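- Each M of coupling partner spent takes one M of starting material with it, by the overall equation.

| flask | starting material | coupling partner | catalyst | time |
|---|---|---|---|---|
| autumn | 0.600 M | 0.480 M | 0.0300 M |  |
| noon | 1.80 M | 0.480 M | 0.0300 M |  |
| winter | 0.600 M | 0.480 M | 0.0900 M |  |
| summer | 0.600 M | 1.40 M | 0.0300 M |  |
| dawn | 1.20 M | 0.160 M | 0.0300 M | 6.7 min |

| run | time / min | [starting material] / M |
|---|---|---|
| autumn run | 0.24 | 0.585 |
| autumn run | 0.73 | 0.557 |
| autumn run | 1.4 | 0.520 |
| autumn run | 2.2 | 0.470 |
| autumn run | 3.2 | 0.421 |
| autumn run | 4.2 | 0.370 |
| autumn run | 5.4 | 0.348 |
| autumn run | 6.7 | 0.327 |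
| noon run | 0.24 | 1.779 |
| noon run | 0.73 | 1.711 |
| noon run | 1.4 | 1.652 |
| noon run | 2.2 | 1.558 |
| noon run | 3.2 | 1.473 |
| noon run | 4.2 | 1.409 |
| noon run | 5.4 | 1.311 |
| noon run | 6.7 | 1.277 |
| winter run | 0.24 | 0.532 |
| winter run | 0.73 | 0.493 |
| winter run | 1.4 | 0.426 |
| winter run | 2.2 | 0.358 |
| winter run | 3.2 | 0.299 |
| winter run | 4.2 | 0.242 |
| winter run | 5.4 | 0.217 |
| winter run | 6.7 | 0.190 |
| summer run | 0.24 | 0.574 |
| summer run | 0.73 | 0.482 |
| summer run | 1.4 | 0.391 |
| summer run | 2.2 | 0.325 |
| summer run | 3.2 | 0.215 |
| summer run | 4.2 | 0.170 |
| summer run | 5.4 | 0.115 |
| summer run | 6.7 | 0.062 |

(scatter of a reading: 0.009 M)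

- Overall: starting material + coupling partner -> target, with catalyst as catalyst.
- Constant volume, constant temperature.
- Bound and free are read together.
- "The second partner" is coupling partner.
- An order is taken over about fifteen percent of the charge, up and down.

* apparent order in [coupling partner] of the starting rate, round the charge of the autumn run (the rate where two percent of its starting material have turned into target)
* apparent order in [starting material] of the starting rate, round the charge of the autumn run (the rate where two percent of its starting material have turned into target) (one fixed amount of target, the same in the runs compared)
* starting material in the dawn run at 6.7 min, as a share of the starting material charged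
* which of these the readings show (the by-product ties up the catalyst / the product binds the second partner / nothing beyond the main steps / a little impurity takes part of the catalyst at once / two substrates go astray together / the substrate is lost by itself)

- A bench rule of thumb follows: where the coupling partner is the limiting reagent, the loss of starting material by the main reaction is bounded by the coupling partner charged.
- In the dawn run this gives the stoichiometric floor, the [starting material] at the start minus the [coupling partner] at the start, 1.04 M. That is 86.7% of the dawn charge.
- The noon run tests the rule, with a floor of 1.32 M.
- At 6.7 min the noon run reads 1.277 M, lower than its floor by 0.0430 M.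
- That gap is 4.78 times the scatter of a reading, so the rule stops here: in the noon run, some starting material leaves without coupling partner.
- The approach to the floor can be read too. Over its first 1.4 min, the noon run loses starting material at 0.220 min⁻¹ per M of coupling partner charged.
- My own reckoning charges that whole early loss to the coupling partner and treats it as pseudo-first-order at that reading, so 77.1% of it is used in the noon run by 6.7 min.
- By this reckoning the noon run has 0.153 M of starting material gone by the other route, or 8.49% of its charge.
- I assume that the dawn run uses the same fraction of its coupling partner and loses the same share of its charge, which the readings do not prove. The dawn run then keeps 81.2%.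
- The forecast gives orders of 0.9 in coupling partner and 0.5 in starting material, 82.5% left in the dawn run against the 81.2% of my reckoning, and the choice "two substrates go astray together", on this ground: “This suggests a second-order loss, though a first-order loss isn't firmly excluded.”

- The dawn run gives 79.4%, which is 1.8 percentage points under my reckoning, and the apparent orders are 1.0 in coupling partner and 0.59 in starting material.
- The answer to the last question is that the substrate is lost by itself, with a first-order constant of 0.0202 min⁻¹.

    catalyst + starting material ⇌ catalyst-substrate complex, settled at all times (1.310 L mol⁻¹)
    catalyst-substrate complex + coupling partner → target + catalyst + by-product (9.180 L mol⁻¹ min⁻¹)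
    starting material → decomposed substrate (0.02022 min⁻¹)
- In the dawn run, 79.4% of the charge is 0.953 M of starting material, which lies 0.0870 M under the floor of 1.04 M.

(The earlier runs and the new flask come from a simulation with made-up constants; noise was put on by code.)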